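The cyclohexane ring C13–C18 carries its four oxygens (C15, C16, C17, C18) on one face and C12 plus the methyls at C14, C15 and C17 on the other, so it is read as an oxidised cis-5,6-disubstituted cyclohexa-1,3-diene (C15=C16–C17=C18). One [4+2] addition of singlet oxygen across C15/C18, anti to the C13/C14 substituents, closes the peroxide bridge and sets both carbinol centres; the derived cis-enediol then steers osmium onto C16=C17. The precursor, a silyl-protected cis-5-(hydroxymethyl)-1,3,6-trimethylcyclohexa-1,3-diene, arises by thermal 6π closure of an (E,Z,E)-trienoyl oxazolidinone, which lets one enantiomeric series be isolated. Two olefinations then attach the pyranone triene.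

Key step: step 9

Remark on labels and structures: atoms are labelled as in the target (C6 = pyranone carbon bearing the chain, C7–C12 = triene, C13–C18 = ring, C13 bearing C12); β is the ring face of the four oxygens and α the face of C12 and the three ring methyls. Re-reading the target SMILES confirms this all-β oxygen pattern, and diene 13 and endoperoxide 14 as drawn below carry the matching configuration, so no structural correction was needed.

Assumption: the ring configuration of the two imides separated in step 6 is assigned by X-ray diffraction, with the (S)-benzyl centre as internal reference, before 11 is carried on.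

Step 1
Reactants: 1 tiglic aldehyde; 2 ethyl 2-[bis(2,2,2-trifluoroethoxy)phosphoryl]propanoate
Product: 3 ethyl (2Z,4E)-2,4-dimethylhexa-2,4-dienoate
Conditions: KHMDS, 18-crown-6, THF, −78 °C
Reagents that add atoms: none
Why: Still–Gennari olefination; the electron-poor phosphonate with a crown-sequestered potassium ion eliminates under kinetic control to the (Z)-α-methyl enoate, which puts the future C18 cis to C15 as the central alkene of the triene requires, while the E alkene of 1 is untouched.

Step 2
Reactants: 3 ethyl (2Z,4E)-2,4-dimethylhexa-2,4-dienoate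
Product: 4 (2Z,4E)-2,4-dimethylhexa-2,4-dien-1-ol
Conditions: DIBAL-H, CH2Cl2, −78 °C; Rochelle salt work-up
Reagents that add atoms: none
Why: 1,2-reduction of a conjugated ester by DIBAL-H at low temperature gives the allylic alcohol without affecting either alkene geometry.

Step 3
Reactants: 4 (2Z,4E)-2,4-dimethylhexa-2,4-dien-1-ol
Product: 5 (2Z,4E)-2,4-dimethylhexa-2,4-dienal
Conditions: activated MnO2, CH2Cl2, rt; used at once
Reagents that add atoms: none
Why: allylic oxidation on MnO2 is neutral and heterogeneous, so the labile Z-enal should form without Z-to-E isomerisation.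

Step 4
Reactants: 6 diethylphosphonoacetic acid; 7 (4S)-4-benzyl-1,3-oxazolidin-2-one
Product: 9 (4S)-4-benzyl-3-[(diethoxyphosphoryl)acetyl]-1,3-oxazolidin-2-one, via pivalic mixed anhydride 8 (not isolated)
Conditions: PivCl, Et3N, THF, −20 °C; then 7, LiCl, rt
Reagents that add atoms: none
Why: N-acylation of an oxazolidinone through the pivalic mixed anhydride with LiCl-assisted acyl transfer is a standard way to load a carboxylic acid onto this auxiliary, the hindered pivaloyl carbonyl not being attacked.

Step 5
Reactants: 5 (2Z,4E)-2,4-dimethylhexa-2,4-dienal; 9 (4S)-4-benzyl-3-[(diethoxyphosphoryl)acetyl]-1,3-oxazolidin-2-one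
Product: 10 (4S)-4-benzyl-3-[(2E,4Z,6E)-4,6-dimethylocta-2,4,6-trienoyl]-1,3-oxazolidin-2-one
Conditions: LiCl, i-Pr2NEt, MeCN, 0 °C to rt
Reagents that add atoms: none
Why: Horner–Wadsworth–Emmons olefination of a phosphonoacetyl imide under mild LiCl/amine conditions is reliably E-selective and should not isomerise the Z-enal, giving the (2E,4Z,6E)-triene.

Step 6
Reactants: 10 (4S)-4-benzyl-3-[(2E,4Z,6E)-4,6-dimethylocta-2,4,6-trienoyl]-1,3-oxazolidin-2-one
Product: 11 (4S)-4-benzyl-3-{[(1S,6S)-3,5,6-trimethylcyclohexa-2,4-dien-1-yl]carbonyl}-1,3-oxazolidin-2-one (C13 acyl and C14 methyl cis)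
Conditions: toluene (degassed, BHT), 110 °C, sealed; then separation of the two cis diastereomers on silica gel or by crystallisation
Reagents that add atoms: none
Why: thermal 6π electrocyclisation is disrotatory, so the two E termini of the (E,Z,E)-triene become cis at C13/C14; the remote auxiliary should not bias the sense of rotation, so both cis ring antipodes form as diastereomeric imides and the (1S,6S) one is isolated, which is what turns a racemic ring closure into a single enantiomeric series.

Step 7
Reactants: 11 (4S)-4-benzyl-3-{[(1S,6S)-3,5,6-trimethylcyclohexa-2,4-dien-1-yl]carbonyl}-1,3-oxazolidin-2-one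
Product: 12 [(1S,6S)-3,5,6-trimethylcyclohexa-2,4-dien-1-yl]methanol
Conditions: LiBH4, MeOH (1 equiv), THF, 0 °C
Reagents that add atoms: none
Why: reductive cleavage of the N-acyl oxazolidinone by LiBH4 gives the primary alcohol and returns the auxiliary, under conditions too mild to epimerise the allylic C13 centre.

Step 8
Reactants: 12 [(1S,6S)-3,5,6-trimethylcyclohexa-2,4-dien-1-yl]methanol
Product: 13 tert-butyl(dimethyl){[(1S,6S)-3,5,6-trimethylcyclohexa-2,4-dien-1-yl]methoxy}silane (the cis-5-(silyloxymethyl)-1,3,6-trimethylcyclohexa-1,3-diene)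
Conditions: TBSCl, imidazole, DMF, 0 °C to rt
Reagents that add atoms: tert-butyldimethylsilyl chloride, CC(C)(C)[Si](C)(C)Cl
Why: standard silylation of a primary alcohol; the ether removes a free hydroxyl that could steer singlet oxygen towards ene chemistry and is stable up to step 13.

Step 9
Reactants: 13 tert-butyl(dimethyl){[(1S,6S)-3,5,6-trimethylcyclohexa-2,4-dien-1-yl]methoxy}silane
Product: 14 tert-butyl(dimethyl){[(1R,4S,7S,8S)-1,5,7-trimethyl-2,3-dioxabicyclo[2.2.2]oct-5-en-8-yl]methoxy}silane (O–O bridge from C15 to C18 on the β face, CH2OTBS and C14 methyl α)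
Conditions: O2, tetraphenylporphyrin (cat.), visible light (λ > 450 nm), CH2Cl2, −78 °C; no base, cold work-up
Reagents that add atoms: dioxygen, O=O
Why: Photosensitised singlet oxygen adds in a concerted suprafacial [4+2] fashion to the termini C15 and C18 of the ring-held s-cis diene, the reaction type by which cyclohexa-1,3-dienes give 2,3-dioxabicyclo[2.2.2]oct-5-enes (α-terpinene to ascaridole). The 1,2-dioxane ring is closed by cycloaddition, both C–O bonds forming in one event so that the O–O unit bridges C15 and C18 across one face. C15 and C18 are therefore set together and cis to each other, and their sense is dictated by the C13/C14 centres: A(1,2) strain with the C15 methyl forces the C14 methyl pseudoaxial and, with the cis CH2OTBS group at C13, closes the α face, so O2 should arrive on the β face. The step needs π-facial selectivity and [4+2] over ene periselectivity; the first comes from that pseudoaxial methyl, the second from the locked cisoid diene, the low temperature and the non-polar solvent, with the silyl ether excluding hydroxyl-directed ene attack. Base is kept out so that the peroxide carbon C18, which carries a hydrogen, cannot enter a Kornblum–DeLaMare rearrangement.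

Step 10
Reactants: 14 tert-butyl(dimethyl){[(1R,4S,7S,8S)-1,5,7-trimethyl-2,3-dioxabicyclo[2.2.2]oct-5-en-8-yl]methoxy}silane
Product: 15 (1R,4S,5S,6S)-5-{[tert-butyl(dimethyl)silyl]oxymethyl}-1,3,6-trimethylcyclohex-2-ene-1,4-diol (C15-OH and C18-OH both β)
Conditions: thiourea, MeOH (reagent grade), rt
Reagents that add atoms: none
Why: thiourea reduces the O–O bond of bicyclic endoperoxides to cis-1,4-diols under neutral conditions, leaving both C–O bonds (hence C15 and C18), the alkene and the silyl ether untouched.

Step 11
Reactants: 15 (1R,4S,5S,6S)-5-{[tert-butyl(dimethyl)silyl]oxymethyl}-1,3,6-trimethylcyclohex-2-ene-1,4-diol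
Product: 17 (1R,2R,3S,4S,5S,6S)-5-{[tert-butyl(dimethyl)silyl]oxymethyl}-1,3,6-trimethylcyclohexane-1,2,3,4-tetrol (all four hydroxyls β), via osmate ester 16 (not isolated)
Conditions: OsO4 (1.05 equiv), TMEDA, CH2Cl2, −78 °C; then aq. Na2SO3, THF, 60 °C
Reagents that add atoms: osmium tetroxide, O=[Os](=O)(=O)=O
Why: hydrogen-bond-directed dihydroxylation, in which the OsO4·TMEDA complex is held by the two β allylic hydroxyls (C15, C18) and adds [3+2] to the β face of C16=C17, setting C16 and C17 syn to the existing oxygens, while the α face is in addition shielded by the C15 methyl.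

Step 12
Reactants: 17 (1R,2R,3S,4S,5S,6S)-5-{[tert-butyl(dimethyl)silyl]oxymethyl}-1,3,6-trimethylcyclohexane-1,2,3,4-tetrol
Product: 18 the O16,O18-diacetate of 17 (C15-OH and C17-OH free, CH2OTBS retained, configuration unchanged)
Conditions: Ac2O, pyridine, DMAP (cat.), CH2Cl2, 0 °C to rt
Reagents that add atoms: acetic anhydride, CC(=O)OC(C)=O
Why: nucleophile-catalysed acylation should take the two equatorial secondary hydroxyls (C16, C18) and leave the two axial tertiary ones (C15, C17), which do not acylate under these mild conditions.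

Step 13
Reactants: 18 the O16,O18-diacetate of 17
Product: 19 primary alcohol: 18 with CH2OH at C13 (16β,18β-diacetoxy-15β,17β-dihydroxy-14α,15α,17α-trimethylcyclohexyl-13α-methanol)
Conditions: HF·pyridine, pyridine, THF, 0 °C to rt
Reagents that add atoms: none
Why: buffered HF·pyridine cleaves the primary TBS ether under weakly acidic conditions, which avoids the base-induced acetyl shift from O18 to O12 that fluoride/alkoxide conditions could cause.

Step 14
Reactants: 19 primary alcohol (C12-OH)
Product: 20 aldehyde: 16β,18β-diacetoxy-15β,17β-dihydroxy-14α,15α,17α-trimethylcyclohexane-13α-carbaldehyde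
Conditions: Dess–Martin periodinane, pyridine, CH2Cl2, 0 °C to rt; used at once
Reagents that add atoms: none
Why: Dess–Martin oxidation is non-basic, so the aldehyde should form without β-elimination of the equatorial C18 acetate (poorly aligned with the enol π system) and without epimerisation at C13, whose formyl group is already equatorial.

Step 15
Reactants: 20 aldehyde (C12 formyl); 21 2-(triphenylphosphoranylidene)propanal
Product: 22 (E)-enal: (2E)-3-(16β,18β-diacetoxy-15β,17β-dihydroxy-14α,15α,17α-trimethylcyclohex-13α-yl)-2-methylprop-2-enal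
Conditions: toluene, 90 °C
Reagents that add atoms: none
Why: Wittig reaction with the stabilised, non-basic formyl ylide is E-selective for the trisubstituted C11=C12 bond and should stop at the enal, a poorer electrophile than aldehyde 20.

Step 16
Reactants: 23 ethyl 2-methyl-3-oxopentanoate; 24 N-methoxy-N-methylpropanamide
Product: 25 ethyl 2,4-dimethyl-3,5-dioxoheptanoate (mixture of stereoisomers and enol forms)
Conditions: LDA (2.2 equiv), THF, −78 to 0 °C; then 24, −78 °C to rt; aq. HCl
Reagents that add atoms: none
Why: the 2,4-dianion of the β-keto ester is acylated at its more reactive γ-carbon (Claisen-type γ-acylation), and the Weinreb amide holds the tetrahedral adduct until work-up so that the diketo ester is not exposed to base.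

Step 17
Reactants: 25 ethyl 2,4-dimethyl-3,5-dioxoheptanoate
Product: 26 6-ethyl-4-hydroxy-3,5-dimethyl-2H-pyran-2-one
Conditions: DBU, toluene, 80 °C; aq. HCl
Reagents that add atoms: none
Why: DBU-promoted enolisation and lactonisation of the C5 enol oxygen onto the ester (6-exo-trig) gives the 4-hydroxy-2-pyranone with loss of ethanol.

Step 18
Reactants: 26 6-ethyl-4-hydroxy-3,5-dimethyl-2H-pyran-2-one
Product: 27 2-ethyl-6-methoxy-3,5-dimethyl-4H-pyran-4-one
Conditions: MeOTf, CH2Cl2, rt; then aq. NaHCO3
Reagents that add atoms: methyl trifluoromethanesulfonate, COS(=O)(=O)C(F)(F)F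
Why: under neutral conditions the hard methylating agent attacks the most basic oxygen, the lactone carbonyl, and loss of a proton from the hydroxypyrylium gives the 2-methoxy-4-pyranone rather than the 4-methoxy-2-pyranone formed under basic conditions.

Step 19
Reactants: 27 2-ethyl-6-methoxy-3,5-dimethyl-4H-pyran-4-one; 28 (tert-butyldimethylsilyloxy)acetaldehyde
Product: 29 2-[4-{[tert-butyl(dimethyl)silyl]oxy}-3-hydroxybutan-2-yl]-6-methoxy-3,5-dimethyl-4H-pyran-4-one (diastereomer mixture)
Conditions: LiHMDS, THF, −78 °C; then 28; aq. NH4Cl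
Reagents that add atoms: none
Why: the CH2 of the ethyl group is vinylogously α to the pyranone carbonyl and is lithiated selectively (lateral metalation), and aldol addition to the aldehyde forms the C7–C8 bond; both new centres are erased in the next step.

Step 20
Reactants: 29 aldol adduct
Product: 31 2-[(2E)-4-{[tert-butyl(dimethyl)silyl]oxy}but-2-en-2-yl]-6-methoxy-3,5-dimethyl-4H-pyran-4-one, via mesylate 30 (not isolated)
Conditions: MsCl, Et3N, CH2Cl2, 0 °C; then DBU, rt
Reagents that add atoms: none
Why: mesylation followed by DBU gives E1cB elimination through the vinylogous enolate, and A(1,3) strain with the ring methyl should favour the E alkene (CH2OTBS trans to the pyranone).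

Step 21
Reactants: 31 allylic silyl ether
Product: 32 2-[(2E)-4-bromobut-2-en-2-yl]-6-methoxy-3,5-dimethyl-4H-pyran-4-one
Conditions: Ph3PBr2, CH2Cl2, 0 °C to rt
Reagents that add atoms: triphenylphosphine dibromide, BrP(Br)(c1ccccc1)(c1ccccc1)c1ccccc1
Why: triphenylphosphine dibromide converts primary TBS ethers directly into bromides (silyl transfer to bromide, then SN2 on the alkoxyphosphonium ion), with no separate acidic or basic deprotection; the conjugated primary bromide is also the thermodynamic allylic isomer.

Step 22
Reactants: 32 allylic bromide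
Product: 33 diethyl [(2E)-3-(6-methoxy-3,5-dimethyl-4-oxo-4H-pyran-2-yl)but-2-en-1-yl]phosphonate
Conditions: P(OEt)3 (neat), 110 °C
Reagents that add atoms: triethyl phosphite, CCOP(OCC)OCC
Why: Michaelis–Arbuzov reaction at the unhindered primary allylic carbon; SN2 displacement keeps the E alkene.

Step 23
Reactants: 33 pyranone allylic phosphonate; 22 (E)-enal
Product: 34 amaurone B
Conditions: LiHMDS (1 equiv per 33), THF, −78 °C; then 22, −78 to 0 °C
Reagents that add atoms: none
Why: Horner–Wadsworth–Emmons reaction of the conjugation-stabilised allylic phosphonate anion with the enal should give the C9=C10 bond E, the existing C7=C8 and C11=C12 bonds keeping their favoured E geometry; pre-forming the anion with exactly one equivalent of base at low temperature keeps free amide base away from the acetates and tertiary hydroxyls.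

Compound list
1 | tiglic aldehyde, (E)-2-methylbut-2-enal | C/C=C(\C)C=O | starting material
2 | ethyl 2-[bis(2,2,2-trifluoroethoxy)phosphoryl]propanoate | CCOC(=O)C(C)P(=O)(OCC(F)(F)F)OCC(F)(F)F | starting material
3 | ethyl (2Z,4E)-2,4-dimethylhexa-2,4-dienoate | CCOC(=O)/C(C)=C\C(C)=C\C | intermediate
4 | (2Z,4E)-2,4-dimethylhexa-2,4-dien-1-ol | OC/C(C)=C\C(C)=C\C | intermediate
5 | (2Z,4E)-2,4-dimethylhexa-2,4-dienal | O=C/C(C)=C\C(C)=C\C | intermediate
6 | diethylphosphonoacetic acid | OC(=O)CP(=O)(OCC)OCC | starting material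
7 | (4S)-4-benzyl-1,3-oxazolidin-2-one | O=C1N[C@@H](Cc2ccccc2)CO1 | starting material
8 | (diethoxyphosphoryl)acetic pivalic anhydride | CCOP(=O)(OCC)CC(=O)OC(=O)C(C)(C)C | intermediate
9 | (4S)-4-benzyl-3-[(diethoxyphosphoryl)acetyl]-1,3-oxazolidin-2-one | CCOP(=O)(OCC)CC(=O)N1[C@@H](Cc2ccccc2)COC1=O | intermediate
10 | (4S)-4-benzyl-3-[(2E,4Z,6E)-4,6-dimethylocta-2,4,6-trienoyl]-1,3-oxazolidin-2-one | C/C=C(C)/C=C(C)\C=C\C(=O)N1[C@@H](Cc2ccccc2)COC1=O | intermediate
11 | (4S)-4-benzyl-3-{[(1S,6S)-3,5,6-trimethylcyclohexa-2,4-dien-1-yl]carbonyl}-1,3-oxazolidin-2-one | O=C([C@@H]1[C@H](C)C(C)=CC(C)=C1)N1[C@@H](Cc2ccccc2)COC1=O | intermediate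
12 | [(1S,6S)-3,5,6-trimethylcyclohexa-2,4-dien-1-yl]methanol | OC[C@@H]1[C@H](C)C(C)=CC(C)=C1 | intermediate
13 | tert-butyl(dimethyl){[(1S,6S)-3,5,6-trimethylcyclohexa-2,4-dien-1-yl]methoxy}silane | CC(C)(C)[Si](C)(C)OC[C@@H]1[C@H](C)C(C)=CC(C)=C1 | intermediate
14 | tert-butyl(dimethyl){[(1R,4S,7S,8S)-1,5,7-trimethyl-2,3-dioxabicyclo[2.2.2]oct-5-en-8-yl]methoxy}silane | CC(C)(C)[Si](C)(C)OC[C@@H]1[C@H](C)[C@]2(C)C=C(C)[C@H]1OO2 | intermediate
15 | (1R,4S,5S,6S)-5-{[tert-butyl(dimethyl)silyl]oxymethyl}-1,3,6-trimethylcyclohex-2-ene-1,4-diol | CC(C)(C)[Si](C)(C)OC[C@@H]1[C@H](C)[C@@](C)(O)C=C(C)[C@H]1O | intermediate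
16 | cyclic C16,C17 osmate(VI) ester of 17 with chelating TMEDA (dioxo-osmium glycolate) | CC(C)(C)[Si](C)(C)OC[C@@H]1[C@H](C)[C@@](C)(O)[C@@H](O[Os-2]23(=O)(=O)[N+](C)(C)CC[N+]3(C)C)[C@@](C)(O2)[C@H]1O | intermediate
17 | (1R,2R,3S,4S,5S,6S)-5-{[tert-butyl(dimethyl)silyl]oxymethyl}-1,3,6-trimethylcyclohexane-1,2,3,4-tetrol | CC(C)(C)[Si](C)(C)OC[C@@H]1[C@H](C)[C@@](C)(O)[C@@H](O)[C@@](C)(O)[C@H]1O | intermediate
18 | O16,O18-diacetate of 17 (C15-OH, C17-OH free) | CC(C)(C)[Si](C)(C)OC[C@@H]1[C@H](C)[C@@](C)(O)[C@@H](OC(C)=O)[C@@](C)(O)[C@H]1OC(C)=O | intermediate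
19 | 16β,18β-diacetoxy-15β,17β-dihydroxy-14α,15α,17α-trimethylcyclohexyl-13α-methanol | OC[C@@H]1[C@H](C)[C@@](C)(O)[C@@H](OC(C)=O)[C@@](C)(O)[C@H]1OC(C)=O | intermediate
20 | 16β,18β-diacetoxy-15β,17β-dihydroxy-14α,15α,17α-trimethylcyclohexane-13α-carbaldehyde | O=C[C@@H]1[C@H](C)[C@@](C)(O)[C@@H](OC(C)=O)[C@@](C)(O)[C@H]1OC(C)=O | intermediate
21 | 2-(triphenylphosphoranylidene)propanal | CC(C=O)=P(c1ccccc1)(c1ccccc1)c1ccccc1 | starting material
22 | (2E)-3-(16β,18β-diacetoxy-15β,17β-dihydroxy-14α,15α,17α-trimethylcyclohex-13α-yl)-2-methylprop-2-enal | O=C/C(C)=C/[C@@H]1[C@H](C)[C@@](C)(O)[C@@H](OC(C)=O)[C@@](C)(O)[C@H]1OC(C)=O | intermediate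
23 | ethyl 2-methyl-3-oxopentanoate | CCC(=O)C(C)C(=O)OCC | starting material
24 | N-methoxy-N-methylpropanamide | CCC(=O)N(C)OC | starting material
25 | ethyl 2,4-dimethyl-3,5-dioxoheptanoate | CCC(=O)C(C)C(=O)C(C)C(=O)OCC | intermediate
26 | 6-ethyl-4-hydroxy-3,5-dimethyl-2H-pyran-2-one | CCC1=C(C)C(O)=C(C)C(=O)O1 | intermediate
27 | 2-ethyl-6-methoxy-3,5-dimethyl-4H-pyran-4-one | CCc1oc(OC)c(C)c(=O)c1C | intermediate
28 | (tert-butyldimethylsilyloxy)acetaldehyde | CC(C)(C)[Si](C)(C)OCC=O | starting material
29 | 2-[4-{[tert-butyl(dimethyl)silyl]oxy}-3-hydroxybutan-2-yl]-6-methoxy-3,5-dimethyl-4H-pyran-4-one | COc1oc(C(C)C(O)CO[Si](C)(C)C(C)(C)C)c(C)c(=O)c1C | intermediate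
30 | methanesulfonate of 29 | COc1oc(C(C)C(CO[Si](C)(C)C(C)(C)C)OS(C)(=O)=O)c(C)c(=O)c1C | intermediate
31 | 2-[(2E)-4-{[tert-butyl(dimethyl)silyl]oxy}but-2-en-2-yl]-6-methoxy-3,5-dimethyl-4H-pyran-4-one | COc1oc(/C(C)=C/CO[Si](C)(C)C(C)(C)C)c(C)c(=O)c1C | intermediate
32 | 2-[(2E)-4-bromobut-2-en-2-yl]-6-methoxy-3,5-dimethyl-4H-pyran-4-one | COc1oc(/C(C)=C/CBr)c(C)c(=O)c1C | intermediate
33 | diethyl [(2E)-3-(6-methoxy-3,5-dimethyl-4-oxo-4H-pyran-2-yl)but-2-en-1-yl]phosphonate | CCOP(=O)(C/C=C(C)/c1oc(OC)c(C)c(=O)c1C)OCC | intermediate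
34 | amaurone B | COc1oc(/C(C)=C/C=C/C(C)=C/[C@@H]2[C@H](C)[C@@](C)(O)[C@@H](OC(C)=O)[C@@](C)(O)[C@H]2OC(C)=O)c(C)c(=O)c1C | target

Total step count: 23 (16 in the ring series including the auxiliary reagent, 7 for the pyranone phosphonate).
Longest linear sequence: 15 steps (1, 2, 3, 5–15, 23, from tiglic aldehyde).

Steps most likely to fail

1. Step 9. Ene hydroperoxidation (abstraction of the pseudoaxial C13–H or of a methyl hydrogen) or attack from the α face may compete with the β-face [4+2] addition, and the peroxide may rearrange on handling. The fallback replaces O2 by two osmylations and sets out from 13. Catalytic dihydroxylation (OsO4 cat., NMO, acetone–water) of one ring alkene from the open β face should give the C17,C18-diol F1 or its C15,C16-regioisomer F2, both with β hydroxyls. Hydroxyl-directed catalytic dihydroxylation of the remaining alkene (OsO4 cat., Me3NO·2H2O, CH2Cl2, rt) then delivers the second pair of oxygens syn to the first from either regioisomer, and the route is rejoined at tetraol 17.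

2. Step 23. In the last olefination the delocalised phosphonate anion may lose the C7=C8 geometry or react at its remote terminus, and alkoxide formation may shift or remove the acetates. The fallback avoids any added base and sets out from bromide 32 and enal 22. Triphenylphosphine in toluene converts 32 into the allylic phosphonium bromide F3. A Wittig reaction of F3 with 22 in refluxing 1,2-epoxybutane, where the epoxide takes up HBr, followed by catalytic iodine in CH2Cl2 under ambient light to equilibrate any 9Z isomer, should lead to the all-E triene and so back to the route at 34.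

3. Step 6. The ring closure itself is expected to be clean; the risk is that the two cis imides co-elute or co-crystallise, so that no single enantiomeric series is obtained. The fallback sets out from 10, which is cyclised as before. The unseparated imide mixture is reduced with LiBH4 as in step 7 to 12 together with its enantiomer, the (1R,6R)-alcohol F4. The two enantiomers are then separated by preparative supercritical-fluid chromatography on a polysaccharide chiral stationary phase, which returns to the route at 12.

Further compounds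
F1 | step 9 | C17,C18-diol of 13 (17β,18β-dihydroxy, C15=C16 retained) | CC(C)(C)[Si](C)(C)OC[C@@H]1[C@H](C)C(C)=C[C@@](C)(O)[C@H]1O
F2 | step 9 | C15,C16-diol of 13 (15β,16β-dihydroxy, C17=C18 retained) | CC(C)(C)[Si](C)(C)OC[C@@H]1[C@H](C)[C@@](C)(O)[C@@H](O)C(C)=C1
F3 | step 23 | [(2E)-3-(6-methoxy-3,5-dimethyl-4-oxo-4H-pyran-2-yl)but-2-en-1-yl]triphenylphosphonium bromide | COc1oc(/C(C)=C/C[P+](c2ccccc2)(c2ccccc2)c2ccccc2)c(C)c(=O)c1C.[Br-]
F4 | step 6 | [(1R,6R)-3,5,6-trimethylcyclohexa-2,4-dien-1-yl]methanol (enantiomer of 12) | OC[C@H]1[C@@H](C)C(C)=CC(C)=C1
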